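Locants used below: ring A = C1–C5 (C3=C4, methyl on C4); ring B = C1, C5, C6 (OH), C7, C8, C9, C10 (=CH2); oxolane = C11 (quaternary, on C7), C12, C13, C14, O; C14 carries CMe2OAc.
Enabling feature: C1 and C5 are neighbouring ring A carbons that hold C10 and the C6 carbinol on opposite faces. This is the β-carbon/α-carbon pattern of a cyclopent-2-enone with its carbonyl at C4, so a nucleophile at C1 and an aldehyde at C5 deliver both side chains at once.
Retrosynthetic cuts, in order: C9–C10 (ring B), C4–CH3, then C1–C10 together with C5–C6, giving cyclopent-2-enone, a 1-(trimethylsilyl)vinyl metal and aldehyde 9; in 9, C7–C8 (vinyl group) and C14–O (oxolane) lead back to nerol.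
Forward order: the oxolane is made first on the nerol chain, ring A is bought as cyclopentenone, the three pieces are joined in one flask without ring formation, and the seven-membered ring B is closed last between C9 and C10.
Stereochemistry: C11 and C7 from Sharpless epoxidation of nerol and invertive cuprate opening; C14 from Shi epoxidation and invertive 5-exo closure; C1 from a chiral copper–phosphoramidite catalyst; C5 and C6 from the enolate aldol (trans to C1, chair transition state), matched with the Felkin–Anh bias of C7.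

Key step: step 9

Assumption: ligand L = O,O'-[(R)-1,1'-binaphthyl-2,2'-diyl] N,N-bis[(S)-1-phenylethyl]phosphoramidite is taken to give R at C1, on the premise that its antipode gives (S)-3-alkylcycloalkanones in dialkylzinc additions by attack on the other enone face; a test run quenched at the simple ketone would confirm the sense, and the antipodal ligand would be used if it is reversed.

Step 1
Reactants: 1 nerol
Product: 2 (2S,3R)-2,3-epoxynerol
Conditions: Ti(OiPr)4 (10 mol %), L-(+)-diethyl tartrate (12 mol %), t-BuOOH, 4 Å MS, CH2Cl2, −20 °C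
Reagents that add atoms: tert-butyl hydroperoxide, CC(C)(C)OO
Why: Sharpless asymmetric epoxidation of a Z-allylic alcohol, in which the titanium–L-(+)-tartrate catalyst selects the alkene face that gives the (2S,3R)-epoxide and so fixes the future C11 (and C7 before its inversion).

Step 2
Reactants: 2 (2S,3R)-2,3-epoxynerol
Product: 3 (2R,3R)-2-ethenyl-3,7-dimethyloct-6-ene-1,3-diol
Conditions: CH2=CHMgBr, CuI (20 mol %), THF, −40 → −10 °C
Reagents that add atoms: vinylmagnesium bromide, C=C[Mg]Br
Why: copper-catalysed SN2 opening of a 2,3-epoxy alcohol by a vinyl Grignard reagent, which attacks the secondary C2 instead of the fully substituted C3 and inverts it, so that C7 becomes R while C11 keeps its oxygen and configuration.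

Step 3
Reactants: 3 (2R,3R)-2-ethenyl-3,7-dimethyloct-6-ene-1,3-diol
Product: 4 (2R,3R)-1-[(tert-butyldimethylsilyl)oxy]-2-ethenyl-3,7-dimethyloct-6-en-3-ol
Conditions: TBSCl, imidazole, CH2Cl2, 0 °C
Reagents that add atoms: tert-butyldimethylsilyl chloride, CC(C)(C)[Si](C)(C)Cl
Why: chemoselective silyl ether formation at the primary hydroxyl beside a hindered tertiary one, which leaves only the tertiary alcohol free for the ring closure.

Step 4
Reactants: 4 (2R,3R)-1-[(tert-butyldimethylsilyl)oxy]-2-ethenyl-3,7-dimethyloct-6-en-3-ol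
Product: 6 2-[(2S,5R)-5-[(2R)-1-[(tert-butyldimethylsilyl)oxy]but-3-en-2-yl]-5-methyloxolan-2-yl]propan-2-ol, via epoxy alcohol 5 (not isolated)
Conditions: 1,2:4,5-di-O-isopropylidene-β-D-erythro-2,3-hexodiulo-2,6-pyranose (D-fructose-derived Shi ketone, 30 mol %), Oxone (2KHSO5·KHSO4·K2SO4), K2CO3, Bu4NHSO4, aq. Na2B4O7 buffer, MeCN/CH2(OMe)2, 0 °C; then camphorsulfonic acid (10 mol %), CH2Cl2, 0 °C
Reagents that add atoms: potassium peroxymonosulfate (active component of Oxone), [K+].[O-]S(=O)(=O)OO
Why: Shi epoxidation by the dioxirane of the D-fructose-derived ketone oxidises only the electron-rich trisubstituted alkene and gives the R epoxide, and acid then triggers 5-exo-tet opening at the secondary epoxide carbon by the tertiary hydroxyl with inversion, which sets C14 as S and releases the tertiary alcohol.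

Step 5
Reactants: 6 2-[(2S,5R)-5-[(2R)-1-[(tert-butyldimethylsilyl)oxy]but-3-en-2-yl]-5-methyloxolan-2-yl]propan-2-ol
Product: 7 2-[(2S,5R)-5-[(2R)-1-[(tert-butyldimethylsilyl)oxy]but-3-en-2-yl]-5-methyloxolan-2-yl]propan-2-yl acetate
Conditions: Ac2O, Et3N, 4-(dimethylamino)pyridine (1 equiv), CH2Cl2, 40 °C
Reagents that add atoms: acetic anhydride, CC(=O)OC(C)=O
Why: DMAP-catalysed acylation of the tertiary alcohol, which installs the acetate of the target and removes the only acidic proton before the organometallic key step.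

Step 6
Reactants: 7 2-[(2S,5R)-5-[(2R)-1-[(tert-butyldimethylsilyl)oxy]but-3-en-2-yl]-5-methyloxolan-2-yl]propan-2-yl acetate
Product: 8 2-[(2S,5R)-5-[(2R)-1-hydroxybut-3-en-2-yl]-5-methyloxolan-2-yl]propan-2-yl acetate
Conditions: HF·pyridine, pyridine, THF, 0 °C → rt
Reagents that add atoms: none
Why: fluoride-mediated cleavage of the primary silyl ether under pyridine-buffered conditions that leave the tertiary acetate in place.

Step 7
Reactants: 8 2-[(2S,5R)-5-[(2R)-1-hydroxybut-3-en-2-yl]-5-methyloxolan-2-yl]propan-2-yl acetate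
Product: 9 2-[(2S,5R)-5-methyl-5-[(2S)-1-oxobut-3-en-2-yl]oxolan-2-yl]propan-2-yl acetate
Conditions: Dess–Martin periodinane, NaHCO3, CH2Cl2, 0 °C; crude aldehyde used at once
Reagents that add atoms: none
Why: Dess–Martin oxidation of the primary alcohol under buffered, non-basic conditions, chosen so that the α-vinyl aldehyde neither epimerises at C7 nor moves into conjugation (the S descriptor of 9 reflects only the new priority of CHO).

Step 8
Reactants: 10 (1-bromovinyl)trimethylsilane
Product: 11 1-(trimethylsilyl)vinyllithium (cold ethereal solution, carried directly into step 9)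
Conditions: t-BuLi (2.0 equiv), Et2O, −78 °C
Reagents that add atoms: tert-butyllithium, [Li]C(C)(C)C
Why: bromine–lithium exchange on the alkenyl bromide, the second equivalent of t-BuLi destroying the tert-butyl bromide formed so that the vinyllithium persists.

Step 9
Reactants: 11 1-(trimethylsilyl)vinyllithium; 12 cyclopent-2-en-1-one; 9 2-[(2S,5R)-5-methyl-5-[(2S)-1-oxobut-3-en-2-yl]oxolan-2-yl]propan-2-yl acetate
Product: 15 (2R,3R)-2-{(1R,2R)-2-[(2R,5S)-5-(2-acetoxypropan-2-yl)-2-methyloxolan-2-yl]-1-hydroxybut-3-en-1-yl}-3-[1-(trimethylsilyl)ethenyl]cyclopentan-1-one, via alane 13 (not isolated), via aluminium enolate 14 (not isolated)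
Conditions: Me2AlCl, Et2O/hexanes, −78 → −30 °C; CuTC (Cu(O2CC4H3S), copper thiophene-2-carboxylate, 10 mol %), ligand L (20 mol %), 12 (slight excess over the alane), Et2O, −30 °C; then 9, −78 → −40 °C; aq. KNaC4H4O6
Reagents that add atoms: none
Why: Lithium-to-aluminium exchange gives alane 13, whose alkenyl group passes to the chiral copper–phosphoramidite complex and adds to the β-carbon C1 of 12, and the dimethylaluminium enolate 14 so formed attacks aldehyde 9 through C5, so that C1–C10 and C5–C6 are made in one flask. The closest known reaction type is the copper-catalysed asymmetric conjugate addition of alkenylalanes to cyclic enones combined with aldol trapping of the enolate, the three-component coupling used on cyclopentenones for prostaglandin-type targets. No ring is closed. C1 is set by the catalyst, C5 by approach of the aldehyde to the enolate face anti to the C1 substituent, and C6 by the Zimmerman–Traxler chair of the necessarily E cyclic enolate (anti aldol), which coincides with the Felkin–Anh preference of 9 (C11 anti to the incoming enolate). The step needs 1,4- over 1,2-addition and alkenyl over methyl transfer, secured by copper catalysis and the higher transfer aptitude of the sp2 ligand, and aldol addition faster than enolisation of 9, secured by the weakly basic aluminium enolate at −78 °C and by keeping the enone in slight excess so that no free alane meets the aldehyde. Because 9 is a single enantiomer, adducts from the minor enantiomer of 14 are diastereomers and should be removable by chromatography.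

Step 10
Reactants: 15 aldol adduct (C6–OH, C4 ketone)
Product: 16 C6 triethylsilyl ether of 15
Conditions: Et3SiOTf, 2,6-lutidine, CH2Cl2, −78 °C
Reagents that add atoms: triethylsilyl trifluoromethanesulfonate, CC[Si](CC)(CC)OS(=O)(=O)C(F)(F)F
Why: silylation of the hindered β-hydroxy ketone with a silyl triflate and a non-nucleophilic base at low temperature, fast enough to outrun retro-aldol cleavage.

Step 11
Reactants: 16 C6 triethylsilyl ether of 15
Product: 18 C4 enol triflate with the C3=C4 double bond, via potassium enolate 17 (not isolated)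
Conditions: PhNTf2, KN(SiMe3)2 (added last), THF, −78 °C
Reagents that add atoms: N-phenylbis(trifluoromethanesulfonimide), O=S(=O)(N(c1ccccc1)S(=O)(=O)C(F)(F)F)C(F)(F)F
Why: kinetic enolate formation and O-triflation, the amide base removing a proton from the unhindered C3 methylene instead of the tertiary C5 and the more acidic ketone reacting before the acetate, with PhNTf2 present to trap the enolate as it forms.

Step 12
Reactants: 18 C4 enol triflate
Product: 19 C4-methyl cyclopentene (C3=C4) carrying the C1 1-(trimethylsilyl)ethenyl group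
Conditions: Fe(acac)3 (10 mol %), MeMgBr, THF/NMP, −30 → 0 °C
Reagents that add atoms: methylmagnesium bromide, C[Mg]Br
Why: iron-catalysed cross-coupling of an alkenyl triflate with a methyl Grignard reagent, fast enough at −30 °C that the tertiary acetate, the vinylsilane and the terminal alkene should remain untouched.

Step 13
Reactants: 19 C4-methyl cyclopentene vinylsilane
Product: 20 C10 alkenyl iodide (iodine in place of SiMe3)
Conditions: N-iodosuccinimide, (CF3)2CHOH, 0 °C, short reaction time
Reagents that add atoms: N-iodosuccinimide, O=C1CCC(=O)N1I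
Why: ipso-iododesilylation of a vinylsilane (electrophilic substitution with loss of the silyl group), favoured over attack at the other alkenes because only here does loss of silicon make iodination irreversible, and accelerated by the ionising solvent.

Step 14
Reactants: 20 C10 alkenyl iodide
Product: 22 C6 triethylsilyl ether of the target, via C9 borane 21 (not isolated)
Conditions: 9-BBN dimer, THF, rt → 40 °C; then Pd(dppf)Cl2 (15 mol %), AsPh3, Cs2CO3, DMF/THF/H2O (0.005 M), 50 °C
Reagents that add atoms: none
Why: anti-Markovnikov hydroboration of the only monosubstituted alkene by 9-BBN followed by intramolecular B-alkyl Suzuki–Miyaura coupling with the alkenyl iodide forms C9–C10 and closes the seven-membered ring B under high dilution, no stereocentre being created.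

Step 15
Reactants: 22 C6 triethylsilyl ether of the target
Product: 23 target, 2-{(2S,5R)-5-[(3aS,4S,5R,8aR)-4-hydroxy-3-methyl-8-methylidene-1,3a,4,5,6,7,8,8a-octahydroazulen-5-yl]-5-methyloxolan-2-yl}propan-2-yl acetate
Conditions: HF·pyridine, pyridine, THF, 0 °C → rt
Reagents that add atoms: none
Why: fluoride cleavage of the triethylsilyl ether under pyridine-buffered conditions that spare the tertiary acetate and the exocyclic alkene.

Compound list (skeleton locants as defined at the top; the C5 and C6 descriptors change from R to S between 18 and 19 only because substituent priorities change, no bond at these centres being touched)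

1 | nerol, (2Z)-3,7-dimethylocta-2,6-dien-1-ol | CC(C)=CCC/C(C)=C\CO | starting material
2 | (2S,3R)-2,3-epoxynerol, [(2S,3R)-3-methyl-3-(4-methylpent-3-en-1-yl)oxiran-2-yl]methanol | OC[C@@H]1O[C@]1(C)CCC=C(C)C | intermediate
3 | (2R,3R)-2-ethenyl-3,7-dimethyloct-6-ene-1,3-diol | C=C[C@@H]([C@@](O)(C)CCC=C(C)C)CO | intermediate
4 | (2R,3R)-1-[(tert-butyldimethylsilyl)oxy]-2-ethenyl-3,7-dimethyloct-6-en-3-ol | C=C[C@@H]([C@@](O)(C)CCC=C(C)C)CO[Si](C)(C)C(C)(C)C | intermediate
5 | (2R,3R)-1-[(tert-butyldimethylsilyl)oxy]-5-[(2R)-3,3-dimethyloxiran-2-yl]-2-ethenyl-3-methylpentan-3-ol | C=C[C@@H]([C@@](O)(C)CC[C@H]1OC1(C)C)CO[Si](C)(C)C(C)(C)C | intermediate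
6 | 2-[(2S,5R)-5-[(2R)-1-[(tert-butyldimethylsilyl)oxy]but-3-en-2-yl]-5-methyloxolan-2-yl]propan-2-ol | C=C[C@@H]([C@@]1(C)CC[C@@H](C(C)(C)O)O1)CO[Si](C)(C)C(C)(C)C | intermediate
7 | 2-[(2S,5R)-5-[(2R)-1-[(tert-butyldimethylsilyl)oxy]but-3-en-2-yl]-5-methyloxolan-2-yl]propan-2-yl acetate | C=C[C@@H]([C@@]1(C)CC[C@@H](C(C)(C)OC(C)=O)O1)CO[Si](C)(C)C(C)(C)C | intermediate
8 | 2-[(2S,5R)-5-[(2R)-1-hydroxybut-3-en-2-yl]-5-methyloxolan-2-yl]propan-2-yl acetate | C=C[C@@H]([C@@]1(C)CC[C@@H](C(C)(C)OC(C)=O)O1)CO | intermediate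
9 | 2-[(2S,5R)-5-methyl-5-[(2S)-1-oxobut-3-en-2-yl]oxolan-2-yl]propan-2-yl acetate | C=C[C@@H]([C@@]1(C)CC[C@@H](C(C)(C)OC(C)=O)O1)C=O | intermediate
10 | (1-bromovinyl)trimethylsilane | C=C(Br)[Si](C)(C)C | starting material
11 | 1-(trimethylsilyl)vinyllithium | [Li]C(=C)[Si](C)(C)C | intermediate
12 | cyclopent-2-en-1-one | O=C1C=CCC1 | starting material
13 | dimethyl[1-(trimethylsilyl)ethenyl]alane | C[Al](C)C(=C)[Si](C)(C)C | intermediate
14 | dimethyl{[(3R)-3-[1-(trimethylsilyl)ethenyl]cyclopent-1-en-1-yl]oxy}alane | C[Al](C)OC1=C[C@H](C(=C)[Si](C)(C)C)CC1 | intermediate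
15 | (2R,3R)-2-{(1R,2R)-2-[(2R,5S)-5-(2-acetoxypropan-2-yl)-2-methyloxolan-2-yl]-1-hydroxybut-3-en-1-yl}-3-[1-(trimethylsilyl)ethenyl]cyclopentan-1-one; skeleton descriptors 1R,5R,6R,7R,11R,14S | O=C1CC[C@@H](C(=C)[Si](C)(C)C)[C@@H]1[C@H](O)[C@@H](C=C)[C@@]2(C)CC[C@@H](C(C)(C)OC(C)=O)O2 | intermediate
16 | C6 triethylsilyl ether of 15 (1R,5R,6R,7R,11R,14S) | O=C1CC[C@@H](C(=C)[Si](C)(C)C)[C@@H]1[C@H](O[Si](CC)(CC)CC)[C@@H](C=C)[C@@]2(C)CC[C@@H](C(C)(C)OC(C)=O)O2 | intermediate
17 | potassium C4 enolate of 16 with the C3=C4 double bond (1R,5R,6R,7R,11R,14S) | [K]OC1=CC[C@@H](C(=C)[Si](C)(C)C)[C@@H]1[C@H](O[Si](CC)(CC)CC)[C@@H](C=C)[C@@]2(C)CC[C@@H](C(C)(C)OC(C)=O)O2 | intermediate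
18 | C4 enol trifluoromethanesulfonate of 16 with the C3=C4 double bond (1R,5R,6R,7R,11R,14S) | FC(F)(F)S(=O)(=O)OC1=CC[C@@H](C(=C)[Si](C)(C)C)[C@@H]1[C@H](O[Si](CC)(CC)CC)[C@@H](C=C)[C@@]2(C)CC[C@@H](C(C)(C)OC(C)=O)O2 | intermediate
19 | 2-methylcyclopent-2-ene (C3=C4, CH3 on C4) with 1-(trimethylsilyl)ethenyl on C1 and, on C5, the chain C6H(OSiEt3)–C7H(CH=CH2)–oxolane (1R,5S,6S,7R,11R,14S) | CC1=CC[C@@H](C(=C)[Si](C)(C)C)[C@@H]1[C@H](O[Si](CC)(CC)CC)[C@@H](C=C)[C@@]2(C)CC[C@@H](C(C)(C)OC(C)=O)O2 | intermediate
20 | as 19 with 1-iodoethenyl on C1 (1R,5S,6S,7R,11R,14S) | CC1=CC[C@@H](C(=C)I)[C@@H]1[C@H](O[Si](CC)(CC)CC)[C@@H](C=C)[C@@]2(C)CC[C@@H](C(C)(C)OC(C)=O)O2 | intermediate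
21 | as 20 with C7 carrying CH2CH2–B(9-borabicyclo[3.3.1]nonan-9-yl) in place of vinyl (1R,5S,6S,7R,11R,14S) | CC1=CC[C@@H](C(=C)I)[C@@H]1[C@H](O[Si](CC)(CC)CC)[C@@H](CCB3C4CCCC3CCC4)[C@@]2(C)CC[C@@H](C(C)(C)OC(C)=O)O2 | intermediate
22 | C6 triethylsilyl ether of the target (1R,5S,6S,7R,11R,14S) | C=C1CC[C@@H]([C@@]2(C)CC[C@@H](C(C)(C)OC(C)=O)O2)[C@@H](O[Si](CC)(CC)CC)[C@@H]2C(C)=CC[C@@H]12 | intermediate
23 | 2-{(2S,5R)-5-[(3aS,4S,5R,8aR)-4-hydroxy-3-methyl-8-methylidene-1,3a,4,5,6,7,8,8a-octahydroazulen-5-yl]-5-methyloxolan-2-yl}propan-2-yl acetate (1R,5S,6S,7R,11R,14S) | C=C1CC[C@@H]([C@@]2(C)CC[C@@H](C(C)(C)OC(C)=O)O2)[C@@H](O)[C@@H]2C(C)=CC[C@@H]12 | target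

Total step count: 15.
Longest linear sequence: 14 steps (nerol 1 to aldehyde 9 in steps 1–7, then steps 9–15).

Steps most likely to fail

Step 9 (three-component coupling). Face discrimination by the copper catalyst on the small, flat cyclopentenone may be insufficient with the bulky α-silylalkenyl group. The aluminium enolate may also add to the hindered α-branched aldehyde so slowly that deprotonation of 9 at C7 (epimerisation, conjugation) or protonation of the enolate takes over. The fallback splits the coupling into two stages, setting out from enolate 14 and returning at 15. Enolate 14 is quenched with Ac2O to give the isolable enol acetate F1, on which the enantiomeric purity can be checked. F1 is cleaved with MeLi (2 equiv, THF, 0 → −78 °C) to the regiodefined lithium enolate F2, and 9 is added at −78 °C; the more reactive lithium enolate should give 15 through the same chair transition state.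

Step 14 (hydroboration and ring B closure). Hydroboration of the hindered vinyl group may be slow, and in the medium-ring coupling protodeboronation, reductive loss of iodine or intermolecular coupling may outrun closure of the seven-membered ring. The fallback sets out from 20 and returns at 22, using carbonyl addition in place of cross-coupling. Hydroboration as in step 14 (borane 21) followed by NaBO3·4H2O gives the primary alcohol F3, and Dess–Martin oxidation gives the aldehyde F4. CrCl2 with catalytic NiCl2 in DMSO (intramolecular Nozaki–Hiyama–Kishi reaction) joins C10 to C9 and gives the ring B allylic alcohol F5 as a C9 epimer mixture, both epimers being usable. ClCO2Me/pyridine gives the methyl carbonate F6, and Pd(OAc)2, PBu3, HCO2NH4 (formate reduction of the π-allyl complex, hydride delivered to the ring terminus C9) removes the oxygen and gives 22.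

Step 13 (iododesilylation). Iodonium formation at the electron-rich trisubstituted C3=C4 alkene, or protodesilylation in the acidic solvent, may compete with ipso-substitution. The fallback sets out from 18 and returns at 22, with the order of events changed so that no electron-rich alkene is present during iodination. N-Iodosuccinimide in (CF3)2CHOH converts 18, whose ring alkene is deactivated by the triflate, into the iodo enol triflate F7. 9-BBN gives the borane F8, and Pd(dppf)Cl2/AsPh3/Cs2CO3 closes ring B at the more reactive C–I bond to give the bicyclic enol triflate F9. Fe(acac)3/MeMgBr then methylates C4 and gives 22.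

Further compounds
F1 | step 9 | (3R)-3-[1-(trimethylsilyl)ethenyl]cyclopent-1-en-1-yl acetate | CC(=O)OC1=C[C@H](C(=C)[Si](C)(C)C)CC1
F2 | step 9 | lithium (3R)-3-[1-(trimethylsilyl)ethenyl]cyclopent-1-en-1-olate | [Li]OC1=C[C@H](C(=C)[Si](C)(C)C)CC1
F3 | step 14 | as 20 with C7 carrying CH2CH2OH in place of vinyl (C9 primary alcohol) | CC1=CC[C@@H](C(=C)I)[C@@H]1[C@H](O[Si](CC)(CC)CC)[C@@H](CCO)[C@@]2(C)CC[C@@H](C(C)(C)OC(C)=O)O2
F4 | step 14 | as 20 with C7 carrying CH2CHO in place of vinyl (C9 aldehyde) | CC1=CC[C@@H](C(=C)I)[C@@H]1[C@H](O[Si](CC)(CC)CC)[C@@H](CC=O)[C@@]2(C)CC[C@@H](C(C)(C)OC(C)=O)O2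
F5 | step 14 | 9-hydroxy derivative of 22 (C9 epimer mixture) | C=C1C(O)C[C@@H]([C@@]2(C)CC[C@@H](C(C)(C)OC(C)=O)O2)[C@@H](O[Si](CC)(CC)CC)[C@@H]2C(C)=CC[C@@H]12
F6 | step 14 | C9 methyl carbonate of F5 | C=C1C(OC(=O)OC)C[C@@H]([C@@]2(C)CC[C@@H](C(C)(C)OC(C)=O)O2)[C@@H](O[Si](CC)(CC)CC)[C@@H]2C(C)=CC[C@@H]12
F7 | step 13 | as 18 with 1-iodoethenyl on C1 (iodo enol triflate) | FC(F)(F)S(=O)(=O)OC1=CC[C@@H](C(=C)I)[C@@H]1[C@H](O[Si](CC)(CC)CC)[C@@H](C=C)[C@@]2(C)CC[C@@H](C(C)(C)OC(C)=O)O2
F8 | step 13 | as F7 with C7 carrying CH2CH2–B(9-borabicyclo[3.3.1]nonan-9-yl) in place of vinyl | FC(F)(F)S(=O)(=O)OC1=CC[C@@H](C(=C)I)[C@@H]1[C@H](O[Si](CC)(CC)CC)[C@@H](CCB3C4CCCC3CCC4)[C@@]2(C)CC[C@@H](C(C)(C)OC(C)=O)O2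
F9 | step 13 | as 22 with OSO2CF3 on C4 in place of methyl (bicyclic enol triflate) | C=C1CC[C@@H]([C@@]2(C)CC[C@@H](C(C)(C)OC(C)=O)O2)[C@@H](O[Si](CC)(CC)CC)[C@@H]2C(OS(=O)(=O)C(F)(F)F)=CC[C@@H]12
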